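The time of reading, 5.0 h, is where I began: I asked how many half-lives of the electrophile fit into it.

the same everywhere: electrophile 20 mM; gas 5.6 mM (held)

| run | free base | remark | time |
|---|---|---|---|
| noon | 19 mM | run made earlier |  |
| autumn | 71 mM | run made earlier |  |
| birch | 16.0 mM |  | 5.0 h |
| oak | 32.0 mM |  | 5.0 h |
| ash | 64.0 mM |  | 5.0 h |

| run | time / h | electrophile / % | target / % |
|---|---|---|---|
| noon | 0.833 | 92 | 0 |
| noon | 1.50 | 80 | 14 |
| noon | 2.50 | 75 | 21 |
| noon | 3.00 | 73 | 30 |
| noon | 4.00 | 61 | 36 |
| noon | 5.00 | 53 | 40 |
| autumn | 0.833 | 93 | 3 |
| autumn | 1.50 | 83 | 15 |
| autumn | 2.50 | 76 | 22 |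
| autumn | 3.00 | 72 | 26 |
| autumn | 4.00 | 65 | 33 |
| autumn | 5.00 | 55 | 42 |

(readings scatter by 2 percentage points)

- part of the electrophile that has reacted at the end, birch
- part of the electrophile that has reacted at the end, oak
- part of the electrophile that has reacted at the end, ash
- what raising the concentration of free base from its lowest to its highest value here does to the part of the electrophile that has reacted (changes below 5 percentage points count as none) (no change / it rises / it falls)

- at the start none of the gas is in solution
- what has gone from electrophile into another species counts as reacted, even if it can come back

I took the time first. At 5.00 h the noon run had 53% of its electrophile left and the autumn run 55%. From their mean I read an apparent half-life, the time that divides the fraction left by 2 at a pseudo-first-order pace, of 5.62 h. At 2.50 h this half-life gave 73.5% left, and the two runs read 75% and 76%. The time of reading was therefore 0.889 half-lives, which meant 46.0% of the charge reacted.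

Free base came next. By hand, a rate in step with free base gave the autumn run 9.33% left, yet it read 55%. The two runs differed by 2 percentage points, with a scatter of 2 points, so I gave free base no part in the half-life. In free base, oak and ash lay between the two runs, but birch lay just below noon. Taken one for one, the reacted electrophile came to 57.5% of the base charged to birch, so that charge covered it.

Electrophile and gas stood at 20 mM and 5.6 mM in birch, oak and ash, so neither separated these flasks. I reckoned 46.0% for each of them, and no change.

The forecast, drawn from the same two runs, gave 46%, 46% and 46%, with no change: “Oak and ash lie within the tested range”.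

Birch, oak and ash gave 44.9%, 44.9% and 44.9%, so the answer on the trend was no change: from the lowest to the highest free base the part reacted moved by 0.016 points. Ash stood 1.1 points below my count.

    electrophile + nucleophile → acid set free + target (k = 26.0 M⁻¹ h⁻¹)
    gas ⇌ nucleophile, rate k2*(csat - [nucleophile]) (kL = 2.90 h⁻¹)
    free base → decomposition product (k = 2.10 × 10⁻⁴ h⁻¹)
    acid set free + free base ⇌ salt of the base (K = 190 M⁻¹, k = 340 M⁻¹ h⁻¹)
    nucleophile + acid set free ⇌ protonated nucleophile, settled at all times (K = 3700 M⁻¹)
    electrophile + acid set free ⇌ idle adduct, settled at all times (K = 170 M⁻¹)

In ash, electrophile and nucleophile formed target throughout, with the mid-point of that turnover up to the time of reading at 2.35 h, while gas crossed over and nucleophile stood at 4.60 mM after 2.50 h and 4.81 mM after 5.00 h. Meanwhile acid set free passed into protonated nucleophile and salt of the base, which stood at 4.83 mM and 2.87 mM at the time of reading, with 95.4% of the free base still free. With a half-life of 5.62 h, a reading at 20 h is 3.56 half-lives, or 8.49% left, and ash then held 7.99%.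

The earlier runs and the new flask were computed with made-up constants.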